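**Retrosynthetic overview**
The strategy rests on ring A: oxygens at C5 and C8 para to each other, C6–H and C7–OMe between them, and fusion to ring C through C4a–C8a. This is the pattern that a 4-alkenyl-4-hydroxy-3-methoxycyclobutenone gives when it ring-expands across a C=C bond.
Ring A is therefore cut at C5–C4a (electrocyclic closure of a dienylketene) and at C8–C8a (addition of a C6-metalated 4-pyranone to methyl semisquarate, made from dimethyl squarate).
Ring C is bought as pyromeconic acid (C2 bromination, O-methylation), and ring B is joined at C2–C1' by Suzuki coupling with a dibenzyl-protected catechol boronic acid from 3-bromocatechol.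
Order of ring events: rings B and C are joined, the four-membered ring is attached at the future C8a, ring A is formed last from the four-membered ring; then 8-O-methylation and debenzylation.

Key step: step 9

Remark: pyromeconic acid, 3-bromocatechol and dimethyl squarate are taken as purchasable; the target has no stereocentre, and the two carbinol centres that arise on the way are racemic and are destroyed again.

**Route**

Step 1
Reactants: 1 pyromeconic acid (3-hydroxy-4H-pyran-4-one)
Product: 2 2-bromo-3-hydroxy-4H-pyran-4-one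
Conditions: NBS (1.0 equiv), MeCN, 0 °C to rt
Reagents that add atoms: N-bromosuccinimide, O=C1CCC(=O)N1Br
Why: Electrophilic bromination of the enolic 3-hydroxy-4-pyranone should take place at C2, the only ring carbon ortho to the hydroxyl and the position at which this ring class is attacked by electrophiles, and one equivalent of NBS at low temperature should prevent a second bromination.

Step 2
Reactants: 2 2-bromo-3-hydroxy-4H-pyran-4-one
Product: 3 2-bromo-3-methoxy-4H-pyran-4-one
Conditions: MeI, K2CO3, acetone, 40 °C
Reagents that add atoms: iodomethane, CI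
Why: Williamson O-methylation of the acidic enolic hydroxyl is expected to be clean because carbonate is too weak a nucleophile to displace the C2 bromide of this vinylogous acyl bromide.

Step 3
Reactants: 4 3-bromocatechol
Product: 5 1,2-bis(benzyloxy)-3-bromobenzene
Conditions: BnBr (2.3 equiv), K2CO3, DMF, 60 °C
Reagents that add atoms: benzyl bromide, BrCc1ccccc1
Why: Double Williamson benzylation of the catechol should proceed normally, the aryl bromide being inert to carbonate and benzyl bromide.

Step 4
Reactants: 5 1,2-bis(benzyloxy)-3-bromobenzene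
Product: 8 2,3-bis(benzyloxy)phenylboronic acid, via aryllithium 6 (not isolated), via lithium aryl(triisopropoxy)borate 7 (not isolated)
Conditions: B(OiPr)3 (1.3 equiv), n-BuLi (1.1 equiv, added last), THF–toluene, −78 °C; then 1 M HCl, rt
Reagents that add atoms: triisopropyl borate, CC(C)OB(OC(C)C)OC(C)C; water, O
Why: Bromine–lithium exchange at −78 °C is much faster than benzylic deprotonation, and with the borate already present the aryllithium is trapped at once (in situ quench borylation) and the ate complex is hydrolysed to the boronic acid on acidic work-up.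

Step 5
Reactants: 3 2-bromo-3-methoxy-4H-pyran-4-one; 8 2,3-bis(benzyloxy)phenylboronic acid
Product: 9 2-[2,3-bis(benzyloxy)phenyl]-3-methoxy-4H-pyran-4-one
Conditions: Pd(OAc)2 (3 mol %), SPhos (6 mol %), K3PO4, toluene–H2O, 80 °C
Reagents that add atoms: none
Why: Suzuki–Miyaura coupling should be easy at the electron-poor C2–Br bond, which adds readily to zerovalent palladium, and the bulky biarylphosphine with phosphate in a two-phase medium is chosen for the ortho-substituted boronic acid and to spare the base-sensitive pyranone.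

Step 6
Reactants: 10 dimethyl squarate
Product: 11 4-hydroxy-2,3-dimethoxycyclobut-2-en-1-one (racemic)
Conditions: LiAlH(OtBu)3 (1.05 equiv), THF, −78 to −20 °C; then cold 1 M HCl
Reagents that add atoms: none
Why: The bulky, mild hydride should add once to one of the two equivalent carbonyls of the squarate (1,2-reduction), the resulting alkoxide deactivating the remaining vinylogous ester carbonyl; the carbinol centre is formed racemic and is lost in step 7.

Step 7
Reactants: 11 4-hydroxy-2,3-dimethoxycyclobut-2-en-1-one
Product: 12 3-methoxycyclobut-3-ene-1,2-dione (methyl semisquarate)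
Conditions: conc. HCl (cat.), CH2Cl2, rt; kept cold under argon and used at once
Reagents that add atoms: water, O
Why: Acid ionises the allylic carbinol to a cyclobutenyl cation stabilised by the distal methoxy group, water adds at that oxocarbenium carbon and methanol is expelled, a net allylic transposition that is the standard way from squarate adducts to cyclobutenediones.

Step 8
Reactants: 9 2-[2,3-bis(benzyloxy)phenyl]-3-methoxy-4H-pyran-4-one; 12 3-methoxycyclobut-3-ene-1,2-dione
Product: 15 2-[2,3-bis(benzyloxy)phenyl]-6-(1-hydroxy-2-methoxy-4-oxocyclobut-2-en-1-yl)-3-methoxy-4H-pyran-4-one (racemic), via 6-lithiopyranone 13 (not isolated), via lithium alkoxide 14 (not isolated)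
Conditions: LiTMP (lithium 2,2,6,6-tetramethylpiperidide, 1.05 equiv, from 2,2,6,6-tetramethylpiperidine and n-BuLi), THF, −78 °C, 9 added to the base; then transferred into 12 (1.3 equiv), THF, −78 °C; sat. aq NH4Cl
Reagents that add atoms: none
Why: Deprotonative lithiation by the hindered amide should occur at C6–H, the vinylic hydrogen next to the ring oxygen and the kinetically most acidic site of a 4-pyranone (as C2–H is in chromones), and the vinyllithium then adds 1,2 to the carbonyl of 12 that sits next to C–OMe, which is ketone-like, and not to the deactivated vinylogous ester carbonyl, as is the rule for 3-alkoxycyclobutenediones; the carbinol centre is racemic and becomes sp2 in step 9.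

Step 9
Reactants: 15 2-[2,3-bis(benzyloxy)phenyl]-6-(1-hydroxy-2-methoxy-4-oxocyclobut-2-en-1-yl)-3-methoxy-4H-pyran-4-one
Product: 18 2-[2,3-bis(benzyloxy)phenyl]-5,8-dihydroxy-3,7-dimethoxy-4H-chromen-4-one, via dienylketene 16 (not isolated), via 4a-hydro dienone 17 (not isolated)
Conditions: degassed toluene (0.02 M), 110 °C, argon
Reagents that add atoms: none
Why: Heat should open the cyclobutenone by conrotatory 4π electrocyclic cleavage of the bond between the carbonyl carbon and the carbinol carbon, giving the (Z)-dienylketene 16 in which the pyranone C5=C6 bond is the third double bond of a triene. The ketene carbon (the future C5 of the chromone) then bonds to pyranone C5 (the future C4a) in a thermal 6π electrocyclisation, which closes ring A as a six-membered carbocycle, and the dienone 17 enolises to the aromatic 5,8-hydroquinone 18. The closest known reaction is the thermal ring expansion of 4-aryl- and 4-alkenyl-4-hydroxycyclobutenones to hydroquinones (Moore rearrangement), here run with a 4-oxopyranyl group as the alkenyl arm. No lasting stereocentre is made: the racemic carbinol carbon becomes sp2 C8 and the sp3 centre at C4a of 17 is removed by enolisation. The step needs the pyranonyl arm and not the hydroxyl to turn inward toward the ketene, which the strong preference of a donor hydroxyl for outward rotation secures, and once the arm is inward, pyranone C5, which bears a hydrogen, is the only carbon within bonding distance. That carbon is the nucleophilic α-carbon of a vinylogous ester in a weakly aromatic ring, so attack on the electrophilic ketene carbon and rearomatisation should be at least as easy as for the benzene and furan arms that are known to work, and the placement of 5-OH, 6-H, 7-OMe and 8-OH follows from the regiochemistry fixed in step 8.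

Step 10
Reactants: 18 2-[2,3-bis(benzyloxy)phenyl]-5,8-dihydroxy-3,7-dimethoxy-4H-chromen-4-one
Product: 19 2-[2,3-bis(benzyloxy)phenyl]-5-hydroxy-3,7,8-trimethoxy-4H-chromen-4-one
Conditions: MeI (1.1 equiv), K2CO3 (1.1 equiv), degassed acetone, rt, argon
Reagents that add atoms: iodomethane, CI
Why: The 5-hydroxyl is locked in a hydrogen bond to the C4 carbonyl and is far less acidic and nucleophilic, so one equivalent of base and iodomethane should alkylate only the free 8-hydroxyl (Williamson etherification), air being excluded because the hydroquinone anion is easily oxidised.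

Step 11
Reactants: 19 2-[2,3-bis(benzyloxy)phenyl]-5-hydroxy-3,7,8-trimethoxy-4H-chromen-4-one
Product: 20 5,2',3'-trihydroxy-3,7,8-trimethoxyflavone
Conditions: H2 (1 atm), 10% Pd/C, EtOAc–MeOH, rt
Reagents that add atoms: none
Why: Hydrogenolysis over palladium should cleave both aryl benzyl ethers under conditions that leave the tetrasubstituted C2=C3 bond, the carbonyl and the methyl ethers of the flavone untouched.

**Compound list**
1 | pyromeconic acid (3-hydroxy-4H-pyran-4-one) | O=c1ccocc1O | starting material
2 | 2-bromo-3-hydroxy-4H-pyran-4-one | O=c1ccoc(Br)c1O | intermediate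
3 | 2-bromo-3-methoxy-4H-pyran-4-one | COc1c(Br)occc1=O | intermediate
4 | 3-bromocatechol (3-bromobenzene-1,2-diol) | Oc1cccc(Br)c1O | starting material
5 | 1,2-bis(benzyloxy)-3-bromobenzene | Brc1cccc(OCc2ccccc2)c1OCc1ccccc1 | intermediate
6 | [2,3-bis(benzyloxy)phenyl]lithium | [Li]c1cccc(OCc2ccccc2)c1OCc1ccccc1 | intermediate
7 | lithium [2,3-bis(benzyloxy)phenyl]tri(propan-2-yloxy)borate | [Li+].CC(C)O[B-](OC(C)C)(OC(C)C)c1cccc(OCc2ccccc2)c1OCc1ccccc1 | intermediate
8 | 2,3-bis(benzyloxy)phenylboronic acid | OB(O)c1cccc(OCc2ccccc2)c1OCc1ccccc1 | intermediate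
9 | 2-[2,3-bis(benzyloxy)phenyl]-3-methoxy-4H-pyran-4-one | COc1c(-c2cccc(OCc3ccccc3)c2OCc2ccccc2)occc1=O | intermediate
10 | dimethyl squarate (3,4-dimethoxycyclobut-3-ene-1,2-dione) | COC1=C(OC)C(=O)C1=O | starting material
11 | 4-hydroxy-2,3-dimethoxycyclobut-2-en-1-one (racemic) | COC1=C(OC)C(=O)C1O | intermediate
12 | 3-methoxycyclobut-3-ene-1,2-dione (methyl semisquarate) | COC1=CC(=O)C1=O | intermediate
13 | 2-[2,3-bis(benzyloxy)phenyl]-6-lithio-3-methoxy-4H-pyran-4-one | COc1c(-c2cccc(OCc3ccccc3)c2OCc2ccccc2)oc([Li])cc1=O | intermediate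
14 | lithium alkoxide of 15 (lithium 1-{6-[2,3-bis(benzyloxy)phenyl]-5-methoxy-4-oxo-4H-pyran-2-yl}-2-methoxy-4-oxocyclobut-2-en-1-olate, racemic) | [Li+].COc1c(-c2cccc(OCc3ccccc3)c2OCc2ccccc2)oc(C2([O-])C(OC)=CC2=O)cc1=O | intermediate
15 | 2-[2,3-bis(benzyloxy)phenyl]-6-(1-hydroxy-2-methoxy-4-oxocyclobut-2-en-1-yl)-3-methoxy-4H-pyran-4-one (racemic) | COc1c(-c2cccc(OCc3ccccc3)c2OCc2ccccc2)oc(C2(O)C(OC)=CC2=O)cc1=O | intermediate
16 | (Z)-4-{6-[2,3-bis(benzyloxy)phenyl]-5-methoxy-4-oxo-4H-pyran-2-yl}-4-hydroxy-3-methoxybuta-1,3-dien-1-one (dienylketene, pyranonyl cis to the ketenyl group) | O=C=C/C(OC)=C(/O)c1cc(=O)c(OC)c(-c2cccc(OCc3ccccc3)c2OCc2ccccc2)o1 | intermediate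
17 | 2-[2,3-bis(benzyloxy)phenyl]-8-hydroxy-3,7-dimethoxy-4aH-chromene-4,5-dione (racemic keto tautomer) | O=C1C=C(OC)C(O)=C2OC(c3cccc(OCc4ccccc4)c3OCc3ccccc3)=C(OC)C(=O)C12 | intermediate
18 | 2-[2,3-bis(benzyloxy)phenyl]-5,8-dihydroxy-3,7-dimethoxy-4H-chromen-4-one | COc1cc(O)c2c(=O)c(OC)c(-c3cccc(OCc4ccccc4)c3OCc3ccccc3)oc2c1O | intermediate
19 | 2-[2,3-bis(benzyloxy)phenyl]-5-hydroxy-3,7,8-trimethoxy-4H-chromen-4-one | COc1cc(O)c2c(=O)c(OC)c(-c3cccc(OCc4ccccc4)c3OCc3ccccc3)oc2c1OC | intermediate
20 | 5,2',3'-trihydroxy-3,7,8-trimethoxyflavone | COc1cc(O)c2c(=O)c(OC)c(-c3cccc(O)c3O)oc2c1OC | target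

**Totals**
Total step count: 11.
Longest linear sequence: 7 steps (steps 1, 2, 5, 8, 9, 10, 11; the branch through steps 3 and 4 is equally long).

**Steps most likely to fail**

1. Step 8. What may go wrong: deprotonation at C5–H instead of C6–H, conjugate addition of the lithiated pyranone to not yet metalated 9, or attack of the organolithium on 12 at the wrong carbonyl or twice. The fallback sets out from 9 and comes back at 15. Zincation of 9 with TMPZnCl·LiCl (THF, rt) should give the thermally stable {6-[2,3-bis(benzyloxy)phenyl]-5-methoxy-4-oxo-4H-pyran-2-yl}zinc chloride F1, which does not add to the pyranone. Quenching with iodine would give 2-[2,3-bis(benzyloxy)phenyl]-6-iodo-3-methoxy-4H-pyran-4-one F2, which can be purified and its regiochemistry checked. Iodine–magnesium exchange with i-PrMgCl·LiCl (THF, −40 °C) would then give the corresponding pyranonylmagnesium chloride F3 at a defined position, and addition to 12 at −78 °C would give the chloromagnesium alkoxide F4, protonated by aqueous NH4Cl to 15.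

2. Step 9. What may go wrong: the 6π closure onto the cross-conjugated pyranone double bond may be slower than dimerisation or polymerisation of the ketene, or than lactonisation after inward rotation of the hydroxyl. The fallback gives up the ring expansion and buys ring A; it sets out from 5 and comes back at 20.
   - Bromine–lithium exchange of 5 (n-BuLi, THF, −78 °C) to 6, a CO2 quench and acidic work-up would give 2,3-bis(benzyloxy)benzoic acid F5.
   - Friedel–Crafts acylation of purchased 1,2,3,5-tetramethoxybenzene with methoxyacetyl chloride and AlCl3 (Et2O, 0 °C to rt) would give 2-methoxy-1-(2,3,4,6-tetramethoxyphenyl)ethan-1-one F6. In the same flask AlCl3 should remove the ortho methyl ether that is flanked by a second methoxy group, giving 1-(2-hydroxy-3,4,6-trimethoxyphenyl)-2-methoxyethan-1-one F7.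
   - Esterification of F7 with F5 (EDC·HCl, DMAP, CH2Cl2) would give 3,5,6-trimethoxy-2-(methoxyacetyl)phenyl 2,3-bis(benzyloxy)benzoate F8.
   - Baker–Venkataraman rearrangement (LiN(SiMe3)2, THF, −20 °C to rt) would give 1-[2,3-bis(benzyloxy)phenyl]-3-(2-hydroxy-3,4,6-trimethoxyphenyl)-2-methoxypropane-1,3-dione F9.
   - Cyclodehydration (cat. TsOH, toluene, 90 °C) would give 2-[2,3-bis(benzyloxy)phenyl]-3,5,7,8-tetramethoxy-4H-chromen-4-one F10.
   - BCl3 (CH2Cl2, −78 to 0 °C) should then cleave both benzyl ethers and, through chelation to the C4 carbonyl, only the 5-methyl ether, which gives 20 directly.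

3. Step 10. What may go wrong: air oxidation of the hydroquinone anion to the 5,8-quinone during the basic alkylation, and some alkylation of the chelated 5-hydroxyl. The fallback sets out from 15 and comes back at 19. O-Methylation of the tertiary hydroxyl of 15 (MeI, Ag2O, MeCN, rt, dark) would give 2-[2,3-bis(benzyloxy)phenyl]-6-(1,2-dimethoxy-4-oxocyclobut-2-en-1-yl)-3-methoxy-4H-pyran-4-one F11. Heating as in step 9 should open it, with the methoxy group rotating outward, to the (Z)-3,4-dimethoxy dienylketene F12. This should close to 2-[2,3-bis(benzyloxy)phenyl]-3,7,8-trimethoxy-4aH-chromene-4,5-dione F13 and enolise to 19, so the 8-methoxy group is in place before ring A becomes aromatic and no free hydroquinone is handled.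

**Further compounds**
F1 | step 8 | {6-[2,3-bis(benzyloxy)phenyl]-5-methoxy-4-oxo-4H-pyran-2-yl}zinc chloride | COc1c(-c2cccc(OCc3ccccc3)c2OCc2ccccc2)oc([Zn]Cl)cc1=O
F2 | step 8 | 2-[2,3-bis(benzyloxy)phenyl]-6-iodo-3-methoxy-4H-pyran-4-one | COc1c(-c2cccc(OCc3ccccc3)c2OCc2ccccc2)oc(I)cc1=O
F3 | step 8 | {6-[2,3-bis(benzyloxy)phenyl]-5-methoxy-4-oxo-4H-pyran-2-yl}magnesium chloride | COc1c(-c2cccc(OCc3ccccc3)c2OCc2ccccc2)oc([Mg]Cl)cc1=O
F4 | step 8 | chloromagnesium alkoxide of 15 (racemic) | COc1c(-c2cccc(OCc3ccccc3)c2OCc2ccccc2)oc(C2(O[Mg]Cl)C(OC)=CC2=O)cc1=O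
F5 | step 9 | 2,3-bis(benzyloxy)benzoic acid | OC(=O)c1cccc(OCc2ccccc2)c1OCc1ccccc1
F6 | step 9 | 2-methoxy-1-(2,3,4,6-tetramethoxyphenyl)ethan-1-one | COCC(=O)c1c(OC)c(OC)c(OC)cc1OC
F7 | step 9 | 1-(2-hydroxy-3,4,6-trimethoxyphenyl)-2-methoxyethan-1-one | COCC(=O)c1c(O)c(OC)c(OC)cc1OC
F8 | step 9 | 3,5,6-trimethoxy-2-(methoxyacetyl)phenyl 2,3-bis(benzyloxy)benzoate | COCC(=O)c1c(OC(=O)c2cccc(OCc3ccccc3)c2OCc2ccccc2)c(OC)c(OC)cc1OC
F9 | step 9 | 1-[2,3-bis(benzyloxy)phenyl]-3-(2-hydroxy-3,4,6-trimethoxyphenyl)-2-methoxypropane-1,3-dione (racemic) | COC(C(=O)c1cccc(OCc2ccccc2)c1OCc1ccccc1)C(=O)c1c(O)c(OC)c(OC)cc1OC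
F10 | step 9 | 2-[2,3-bis(benzyloxy)phenyl]-3,5,7,8-tetramethoxy-4H-chromen-4-one | COc1cc(OC)c2c(=O)c(OC)c(-c3cccc(OCc4ccccc4)c3OCc3ccccc3)oc2c1OC
F11 | step 10 | 2-[2,3-bis(benzyloxy)phenyl]-6-(1,2-dimethoxy-4-oxocyclobut-2-en-1-yl)-3-methoxy-4H-pyran-4-one (racemic) | COc1c(-c2cccc(OCc3ccccc3)c2OCc2ccccc2)oc(C2(OC)C(OC)=CC2=O)cc1=O
F12 | step 10 | (Z)-4-{6-[2,3-bis(benzyloxy)phenyl]-5-methoxy-4-oxo-4H-pyran-2-yl}-3,4-dimethoxybuta-1,3-dien-1-one | O=C=C/C(OC)=C(/OC)c1cc(=O)c(OC)c(-c2cccc(OCc3ccccc3)c2OCc2ccccc2)o1
F13 | step 10 | 2-[2,3-bis(benzyloxy)phenyl]-3,7,8-trimethoxy-4aH-chromene-4,5-dione (racemic) | O=C1C=C(OC)C(OC)=C2OC(c3cccc(OCc4ccccc4)c3OCc3ccccc3)=C(OC)C(=O)C12
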